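The flask gets less partner per substrate than zeta and more than alpha, with 1.00 partner per substrate.

| flask | left-handed substrate | right-handed substrate | partner | free catalyst | precatalyst | remark | time |
|---|---|---|---|---|---|---|---|
| zeta | 0.12 M | 0.12 M | 0.50 M | 25 mM | 0.14 mM | run made earlier |  |
| alpha | 0.50 M | 0.50 M | 0.50 M | 25 mM | 0.14 mM | run made earlier |  |
| flask | 0.25 M | 0.25 M | 0.500 M | 25 mM | 0.14 mM |  | 15 min |

| run | time / min | left-handed product / % | right-handed product / % | left-handed substrate / % |
|---|---|---|---|---|
| zeta | 0.667 | 5.4 | 2.9 | 44.4 |
| zeta | 1.00 | 8.1 | 3.6 | 41.8 |
| zeta | 1.50 | 11.6 | 5.2 | 38.4 |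
| zeta | 2.50 | 16.4 | 7.7 | 33.3 |
| zeta | 4.00 | 23.0 | 11.7 | 27.6 |
| zeta | 6.00 | 29.9 | 16.3 | 20.6 |
| zeta | 10.0 | 37.4 | 23.4 | 12.5 |
| alpha | 1.33 | 8.5 | 4.0 | 41.4 |
| alpha | 2.50 | 14.1 | 6.9 | 36.0 |
| alpha | 4.00 | 18.5 | 9.3 | 31.9 |
| alpha | 5.00 | 20.9 | 11.0 | 29.4 |
| alpha | 6.00 | 22.1 | 11.8 | 28.2 |
| alpha | 8.00 | 25.4 | 13.2 | 25.7 |
| alpha | 10.0 | 26.2 | 14.4 | 23.2 |

(readings scatter by 0.3 percentage points)

- free catalyst is single-handed; left-handed substrate and right-handed substrate are mirror images of each other, charged as a racemate, each of them at the stated concentration
- steps thought possible: partner + free catalyst + left-handed substrate -> free catalyst + left-handed product; partner + free catalyst + right-handed substrate -> free catalyst + right-handed product; left-handed substrate + racemization catalyst <-> right-handed substrate + racemization catalyst; partner + free catalyst -> spent catalyst; partner + precatalyst -> racemization catalyst + spent reagent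
- an excess is the difference of the two amounts in percent of their sum
- an excess is below zero if the other one leads

1. left-handed product and right-handed product together, in percent of the left-handed substrate and right-handed substrate charged together, at 15 min
2. excess of left-handed product over right-handed product in the product at 15 min
3. whether the exchange between left-handed substrate and right-handed substrate keeps pace with the reaction: how far the product's excess at 15 min gets from its value without exchange to its value with instant exchange (above 80% keeps pace, below 20% hardly takes part, else lags behind)

Note the oddity: alpha holds 4.17 times the substrate of zeta, yet at 2.50 min it has turned 21.0% of its charge against zeta's 24.1%; at 10.0 min it shows 40.6% against 60.8%. Write the partner balance, one partner per substrate turned: at that time the fraction of partner left is 18.8% in alpha and 70.8% in zeta. So take each substrate as falling in proportion to itself and to partner.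

Let l and r be the fractions of left- and right-handed substrate left. Zeta's last reading gives 2.20 for ln l over ln r, the selectivity factor s. Left-handed substrate and product there sum to half the charge, so take exchange as hardly taking part.

Zeta's mean partner gives a left-handed constant of 0.325 /M/min, and the mean of both constants is 0.236 /M/min. In the flask, partner fraction b equals the mean of l and r, so treat it as second-order: 1/b gains 1.77 by 15 min. Integrate b over time: l = 24.6%, r = 52.8%. That reckons 61.3% turned and an excess of 23.0%, against 37.5% with instant exchange.

The forecast, slightly higher than this reckoning on both, gives 62.5%, 23.5% and hardly takes part: “So exchange is very slow”.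

The flask gives 62.8% and 22.9%; exchange hardly takes part, getting 0.40% of the way.

    partner + free catalyst + left-handed substrate → free catalyst + left-handed product (k = 14.0 /M²/min)
    partner + free catalyst + right-handed substrate → free catalyst + right-handed product (k = 6.30 /M²/min)
    left-handed substrate + racemization catalyst ⇌ right-handed substrate + racemization catalyst, rate k3*[racemization catalyst]*[left-handed substrate] forward; the back reaction follows from the equilibrium constant (k = 3.10 /M/min)
    partner + free catalyst → spent catalyst (k = 0.0110 /M/min)
    partner + precatalyst → racemization catalyst + spent reagent (k = 3.30 /M/min)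

The flask keeps 37% of its partner. It keeps 23% of its left-handed substrate. Put s on that l: it gives r = 51.3%, and the flask keeps 51% of its right-handed substrate. Put it on the neighbour charged with 0.12 M of partner, which keeps 74% of its left-handed substrate: it gives r = 87.2%, and that neighbour keeps 87% of its right-handed substrate.

The readings were generated by integration with constants of no real substance.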